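**Plan**

- Ring labels: A is the central anisole ring, B the 4-hydroxyphenyl ring, C the para-phenylene ring, D the benzoic acid ring. On ring D the carboxyl carbon (C1) is ortho to C6, which carries the CH2CH2 bridge to ring C. The ring-D-side CH2 is therefore the methyl carbon of an ortho-toluate, and the ring-C-side CH2 is benzylic, so it can be carried as a lactone CH–O carbon that hydrogenolysis turns back into CH2.
- Cuts, in retrosynthetic order: (i) the D-ring 2-OH back to OMe and the B-ring OH back to OBn; (ii) the acid reconnected to the ring-C-side bridge carbon as a 3-aryl-3,4-dihydroisocoumarin; (iii) the CH2–CH bond of that lactone (toluate carbanion plus aldehyde); (iv) the ring-C carbon–oxygen bond of the A–O–C diaryl ether (SNAr); (v) the A/B bridge at the stilbene level (Wittig).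
- Forward: B is joined to A by Wittig olefination and the alkene is saturated with diimide. Ring C is attached by SNAr as a benzaldehyde. Ring D is joined by lateral lithiation and addition, and the only ring formed in the route, the δ-lactone, closes in the same flask. Hydrogenolysis then opens the lactone and removes the benzyl group, and BCl3 frees the phenol beside the acid.
- Stereochemistry: the target has no stereocentre. The lactone C3 is made racemic and is erased by the hydrogenolysis.

Key step: step 5

Remark on the chemistry: the target is achiral, so it is a single compound as drawn and no enantioselective step is needed. Alkene 5 is carried as its E/Z mixture because the double bond is reduced in the next step.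

**Route**

Step 1
Reactants: 1 4-(benzyloxy)benzyl chloride
Product: 2 (4-benzyloxybenzyl)triphenylphosphonium chloride
Conditions: PPh3, toluene, reflux
Reagents that add atoms: triphenylphosphine, c1ccc(cc1)P(c1ccccc1)c1ccccc1
Why: SN2 quaternisation of triphenylphosphine by the reactive benzylic chloride (phosphonium salt formation) should give the salt, which is expected to precipitate from hot toluene.

Step 2
Reactants: 2 (4-benzyloxybenzyl)triphenylphosphonium chloride; 3 3-hydroxy-5-methoxybenzaldehyde
Product: 5 3-[2-(4-benzyloxyphenyl)ethenyl]-5-methoxyphenol (E/Z mixture), via benzylic phosphonium ylide 4 (not isolated)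
Conditions: KOtBu (2.4 equiv), THF, 0 °C → rt; aq. NH4Cl
Reagents that add atoms: none
Why: Wittig reaction in which one equivalent of base converts 3 into its phenoxide (meta to the formyl group, so the aldehyde is not deactivated by conjugation) and the other forms the semi-stabilised ylide 4, which should olefinate the aldehyde.

Step 3
Reactants: 5 3-[2-(4-benzyloxyphenyl)ethenyl]-5-methoxyphenol (E/Z mixture)
Product: 6 3-[2-(4-benzyloxyphenyl)ethyl]-5-methoxyphenol
Conditions: TsNHNH2, NaOAc, THF/H2O, reflux
Reagents that add atoms: none
Why: Diimide reduction, in which diimide released from the sulfonyl hydrazide delivers two hydrogens to the stilbene C=C in a concerted syn transfer and leaves the benzyl ether, which catalytic hydrogenation would endanger, untouched.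

Step 4
Reactants: 6 3-[2-(4-benzyloxyphenyl)ethyl]-5-methoxyphenol; 7 4-fluorobenzaldehyde
Product: 8 4-{3-[2-(4-benzyloxyphenyl)ethyl]-5-methoxyphenoxy}benzaldehyde
Conditions: K2CO3, DMF, 120 °C
Reagents that add atoms: none
Why: Nucleophilic aromatic substitution (SNAr, addition–elimination) in which the phenoxide of 6 attacks C4 of 7, the para-formyl group stabilises the Meisenheimer intermediate and fluoride leaves, while the benzyl and methyl ethers are inert to carbonate.

Step 5
Reactants: 9 methyl 2,4-dimethoxy-6-methylbenzoate; 8 4-{3-[2-(4-benzyloxyphenyl)ethyl]-5-methoxyphenoxy}benzaldehyde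
Product: 12 racemic 3-(4-{3-[2-(4-benzyloxyphenyl)ethyl]-5-methoxyphenoxy}phenyl)-6,8-dimethoxy-3,4-dihydroisocoumarin, via lithiated toluate 10 (not isolated), via lithium alkoxide adduct 11 (not isolated)
Conditions: LDA (1.6 equiv), THF, −78 °C, 9 (1.5 equiv) added to the base; then 8 (1.0 equiv), −78 °C → rt; aq. NH4Cl
Reagents that add atoms: none
Why: LDA removes a proton from the C6 methyl group of 9, which is acidified by the ortho ester (anion 10 is an extended ester enolate of the o-quinodimethane type), and 10 adds through its benzylic carbon to the non-enolisable aldehyde 8 to give alkoxide 11. On warming, the alkoxide oxygen attacks the neighbouring ester carbonyl (6-exo-trig acyl substitution) and expels methoxide, which closes the δ-lactone ring of 12. The closest known reaction type is the lateral lithiation of ortho-toluates and their addition to aromatic aldehydes to give 3-aryl-3,4-dihydroisocoumarins. The new stereocentre at C3 forms without any controlling element and is therefore racemic, which is acceptable because step 6 turns this carbon into a CH2 group. The selectivity needed is lateral deprotonation in preference to ring or methoxy metalation and to attack of the base or of 10 on an ester carbonyl; the ortho ester directs the amide base to the methyl group, both positions flanking the ester are substituted, and slow addition of 9 to excess LDA at −78 °C keeps free ester away from the anion.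

Step 6
Reactants: 12 racemic 3-(4-{3-[2-(4-benzyloxyphenyl)ethyl]-5-methoxyphenoxy}phenyl)-6,8-dimethoxy-3,4-dihydroisocoumarin
Product: 13 2-[2-(4-{3-[2-(4-hydroxyphenyl)ethyl]-5-methoxyphenoxy}phenyl)ethyl]-4,6-dimethoxybenzoic acid
Conditions: H2 (4 bar), 10% Pd/C, AcOH/EtOAc, 50 °C
Reagents that add atoms: none
Why: Catalytic hydrogenolysis, in which the lactone C3–O bond is a secondary benzylic carboxylate bond activated by the para-aryloxy group and should be cleaved to CH2 and the free acid (as is known for 3-aryl-dihydroisocoumarins and 3-arylphthalides), while the benzyl ether is removed in the same operation and the only stereocentre disappears.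

Step 7
Reactants: 13 2-[2-(4-{3-[2-(4-hydroxyphenyl)ethyl]-5-methoxyphenoxy}phenyl)ethyl]-4,6-dimethoxybenzoic acid
Product: 14 2-hydroxy-6-[2-(4-{3-[2-(4-hydroxyphenyl)ethyl]-5-methoxyphenoxy}phenyl)ethyl]-4-methoxybenzoic acid (CNP0188714.0)
Conditions: BCl3 (1 M in CH2Cl2, 5 equiv), CH2Cl2, −78 → 0 °C; then ice-water
Reagents that add atoms: none
Why: Chelation-controlled Lewis-acid ether cleavage, in which boron bound to the carboxyl group forms a six-membered chelate with the ortho-methoxy oxygen and chloride removes that methyl group by SN2, whereas the para-methoxy group of ring D and the ring-A methoxy group have no neighbouring carbonyl and should survive at or below 0 °C.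

**Compound list**

1 | 4-(benzyloxy)benzyl chloride | ClCc1ccc(OCc2ccccc2)cc1 | starting material
2 | (4-benzyloxybenzyl)triphenylphosphonium chloride | [Cl-].c1ccc(cc1)[P+](Cc1ccc(OCc2ccccc2)cc1)(c1ccccc1)c1ccccc1 | intermediate
3 | 3-hydroxy-5-methoxybenzaldehyde | COc1cc(O)cc(C=O)c1 | starting material
4 | (4-benzyloxybenzylidene)triphenylphosphorane (ylide) | c1ccc(cc1)P(=Cc1ccc(OCc2ccccc2)cc1)(c1ccccc1)c1ccccc1 | intermediate (not isolated)
5 | 3-[2-(4-benzyloxyphenyl)ethenyl]-5-methoxyphenol, E/Z mixture (double-bond geometry left open on purpose) | COc1cc(O)cc(C=Cc2ccc(OCc3ccccc3)cc2)c1 | intermediate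
6 | 3-[2-(4-benzyloxyphenyl)ethyl]-5-methoxyphenol | COc1cc(O)cc(CCc2ccc(OCc3ccccc3)cc2)c1 | intermediate
7 | 4-fluorobenzaldehyde | O=Cc1ccc(F)cc1 | starting material
8 | 4-{3-[2-(4-benzyloxyphenyl)ethyl]-5-methoxyphenoxy}benzaldehyde | COc1cc(CCc2ccc(OCc3ccccc3)cc2)cc(Oc2ccc(C=O)cc2)c1 | intermediate
9 | methyl 2,4-dimethoxy-6-methylbenzoate | COC(=O)c1c(C)cc(OC)cc1OC | starting material
10 | methyl 2-(lithiomethyl)-4,6-dimethoxybenzoate (lithiated toluate) | [Li]Cc1cc(OC)cc(OC)c1C(=O)OC | intermediate (not isolated)
11 | lithium 1-(4-{3-[2-(4-benzyloxyphenyl)ethyl]-5-methoxyphenoxy}phenyl)-2-[3,5-dimethoxy-2-(methoxycarbonyl)phenyl]ethanolate, racemic | [Li+].COc1cc(CCc2ccc(OCc3ccccc3)cc2)cc(Oc2ccc(C([O-])Cc3cc(OC)cc(OC)c3C(=O)OC)cc2)c1 | intermediate (not isolated)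
12 | 3-(4-{3-[2-(4-benzyloxyphenyl)ethyl]-5-methoxyphenoxy}phenyl)-6,8-dimethoxy-3,4-dihydroisocoumarin, racemic at C3 | COc1cc(CCc2ccc(OCc3ccccc3)cc2)cc(Oc2ccc(C3Cc4cc(OC)cc(OC)c4C(=O)O3)cc2)c1 | intermediate
13 | 2-[2-(4-{3-[2-(4-hydroxyphenyl)ethyl]-5-methoxyphenoxy}phenyl)ethyl]-4,6-dimethoxybenzoic acid | COc1cc(CCc2ccc(O)cc2)cc(Oc2ccc(CCc3cc(OC)cc(OC)c3C(=O)O)cc2)c1 | intermediate
14 | 2-hydroxy-6-[2-(4-{3-[2-(4-hydroxyphenyl)ethyl]-5-methoxyphenoxy}phenyl)ethyl]-4-methoxybenzoic acid (CNP0188714.0, achiral) | COc1cc(CCc2ccc(O)cc2)cc(Oc2ccc(CCc3cc(OC)cc(O)c3C(=O)O)cc2)c1 | target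

**Step count**

Total steps: 7. Longest linear sequence: 7 steps (1 → 2 → 5 → 6 → 8 → 12 → 13 → 14), with 3, 7 and 9 entering as commercial partners.

**Steps most likely to fail, with fallbacks**

Step 5. The lithiated toluate may be consumed by Claisen-type self-condensation with ester that has not yet been deprotonated, or the alkoxide may fail to close fully and leave open hydroxy ester. The fallback changes the activating group from ester to carboxylate and sets out from 8. Commercial 2,4-dimethoxy-6-methylbenzoic acid F1 would be deprotonated twice with LDA (2.2 equiv, THF, −78 → 0 °C) to give lithium 2-(lithiomethyl)-4,6-dimethoxybenzoate F2, a dianion that cannot self-condense. Its addition to 8 and acidification should give racemic 2-[2-(4-{3-[2-(4-benzyloxyphenyl)ethyl]-5-methoxyphenoxy}phenyl)-2-hydroxyethyl]-4,6-dimethoxybenzoic acid F3. This hydroxy acid is expected to lactonise on acidic work-up, or with a trace of TsOH in CH2Cl2 at rt, which returns to the route at 12.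

Step 6. The benzyl ether should leave readily, but the lactone C–O bond may resist hydrogenolysis, and more forcing conditions could begin to saturate an aromatic ring. The fallback opens the lactone by elimination instead and sets out from 12. KOtBu in DMSO/THF at rt should remove a C4 proton (again a lateral ortho-toluate position) and expel the carboxylate from C3 (E1cB), giving (E)-2-[2-(4-{3-[2-(4-benzyloxyphenyl)ethyl]-5-methoxyphenoxy}phenyl)ethenyl]-4,6-dimethoxybenzoic acid F4 after acidification. Mild hydrogenation (H2 1 atm, Pd/C, EtOAc/MeOH, rt) would then saturate the alkene and remove the benzyl group, returning to the route at 13.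

Step 7. The electron-rich benzoic acid may undergo protodecarboxylation under the Lewis and Brønsted acidic conditions, or a second methoxy group may be lost because chelation through the boron carboxylate is weaker than through a lactone carbonyl. The fallback moves the ether cleavage to the lactone stage and sets out from 12. BCl3 with pentamethylbenzene as benzyl-cation scavenger (CH2Cl2, −78 → 0 °C) should remove the peri 8-O-methyl group by chelation to the lactone carbonyl and the benzyl group at the same time, giving racemic 8-hydroxy-3-(4-{3-[2-(4-hydroxyphenyl)ethyl]-5-methoxyphenoxy}phenyl)-6-methoxy-3,4-dihydroisocoumarin F5. Hydrogenolysis of F5 under the conditions of step 6 would then open the lactone under non-Lewis-acidic conditions and return to the route at 14.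

**Further compounds**

F1 | step 5 | 2,4-dimethoxy-6-methylbenzoic acid | Cc1cc(OC)cc(OC)c1C(=O)O
F2 | step 5 | lithium 2-(lithiomethyl)-4,6-dimethoxybenzoate | [Li]Cc1cc(OC)cc(OC)c1C(=O)O[Li]
F3 | step 5 | 2-[2-(4-{3-[2-(4-benzyloxyphenyl)ethyl]-5-methoxyphenoxy}phenyl)-2-hydroxyethyl]-4,6-dimethoxybenzoic acid, racemic | COc1cc(CCc2ccc(OCc3ccccc3)cc2)cc(Oc2ccc(C(O)Cc3cc(OC)cc(OC)c3C(=O)O)cc2)c1
F4 | step 6 | (E)-2-[2-(4-{3-[2-(4-benzyloxyphenyl)ethyl]-5-methoxyphenoxy}phenyl)ethenyl]-4,6-dimethoxybenzoic acid | COc1cc(CCc2ccc(OCc3ccccc3)cc2)cc(Oc2ccc(/C=C/c3cc(OC)cc(OC)c3C(=O)O)cc2)c1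
F5 | step 7 | 8-hydroxy-3-(4-{3-[2-(4-hydroxyphenyl)ethyl]-5-methoxyphenoxy}phenyl)-6-methoxy-3,4-dihydroisocoumarin, racemic | COc1cc(CCc2ccc(O)cc2)cc(Oc2ccc(C3Cc4cc(OC)cc(O)c4C(=O)O3)cc2)c1
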